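(All runs stem from a simulated flask on assumed constants; the scatter is artificial.)

Starting complex is left over at the end of both earlier runs. At the last readings, free starting complex stands at 61.7% in the gamma run and 50.9% in the delta run, with the curves flat, although 1 equiv of incoming ligand was charged and complex with one exchanged reads 20.4% and 26.3%.

| flask | starting complex | incoming ligand | leaving ligand | remark | time |
|---|---|---|---|---|---|
| gamma | 0.25 M | 1 equiv | 5 equiv | run made earlier |  |
| delta | 0.38 M | 1 equiv | 5 equiv | run made earlier |  |
| flask | 0.50 M | 1.00 equiv | 5.00 equiv |  | 5.0 h |

| run | time / h | complex with one exchanged / % | starting complex / % |
|---|---|---|---|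
| gamma | 0.500 | 12.8 | 75.4 |
| gamma | 0.833 | 16.1 | 69.7 |
| gamma | 1.50 | 18.7 | 64.2 |
| gamma | 3.00 | 20.6 | 62.4 |
| gamma | 6.00 | 20.4 | 61.7 |
| delta | 0.500 | 17.5 | 66.4 |
| delta | 1.50 | 24.4 | 52.9 |
| delta | 3.00 | 26.8 | 50.7 |
| delta | 4.00 | 26.8 | 51.3 |
| delta | 6.00 | 26.3 | 50.9 |

(readings scatter by 0.5 percentage points)

* equivalents of incoming ligand to starting complex, everything else as given, that leave most complex with one exchanged at 5.0 h
* the amount of complex with one exchanged then, in percent of the starting complex charged
* the amount of complex with one exchanged with the amounts as given

- the earlier runs were read with a standard deviation of 0.5 percentage points
- a reading or a percentage of complex with one exchanged counts all its forms, free or not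
- a reading of starting complex is of its free form alone

The reckoning made here therefore assumes that incoming ligand also decays by itself, at a rate following its own amount, while exchange follows free starting complex as well. The share of incoming ligand captured is then the free concentration divided by itself plus a constant. Taking free starting complex midway between the whole charge and its last reading, and setting that share equal to the reading, gives 0.789 M from gamma and 0.803 M from delta. So the break-even concentration, the free starting complex at which exchange and decay take equal parts of incoming ligand, is taken as 0.796 M.

Both runs are flat from 3.00 h, so the flask at 5.0 h should show its end state. Two extreme versions of the flask bracket it. If free starting complex stayed at the whole charge, the capture would be 38.6%. If it sat from the first moment at its end fraction, 40.9% on the trend of the two runs, the capture would be 20.5%. On this reckoning the flask starts at the first and ends at the second, so its capture should lie between them. The midway fraction 70.5% gives 30.7%, the figure this reckoning commits to; it gives none for the best equivalents.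

The forecast says 29%, with a best of 32% at 1.5 equiv, and of that optimum: “An optimum needs an assumed, unobserved second exchange”.

With the amounts as given the flask gives 29.9%; the asked best is 46.5%, at 3.20 equiv of incoming ligand.

    starting complex + incoming ligand → leaving ligand + complex with one exchanged (k = 5.00 × 10⁻⁴ /M/s)
    complex with one exchanged + incoming ligand → leaving ligand + complex with two exchanged (k = 4.00 × 10⁻⁴ /M/s)
    incoming ligand → decomposed reagent (k = 3.80 × 10⁻⁴ /s)
    starting complex + complex with one exchanged ⇌ idle adduct, settled at all times (K = 36.0 /M)

Break-even at 0.796 M serves the flask again: with its simulated end of 43.1% free starting complex, the midway reckoning captures 31.0%. A neighbouring flask, charged at 0.12 M of starting complex with the same equivalents, lies below break-even and ends with 78.4% free starting complex, so the same reckoning gives 11.9%. That neighbour holds 12.1% of complex with one exchanged, all forms counted, at 5.00 h, with less of its charge left of incoming ligand, the limiting reagent, than of starting complex: 0.044% against 78%.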